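**The puzzle.** Compare two flasks. Substrate and reagent make product under a catalyst. I have three runs, and a fourth flask, cedar, to foretell.

all flasks: catalyst 3.00 mM
- maple: substrate 100 mM; reagent 250 mM
- ash: substrate 50.0 mM; reagent 200 mM
- elm: substrate 150 mM; reagent 250 mM
- cedar: substrate 210 mM; reagent 250 mM; time 76 s

- maple run (time / s: [product] / mM): 3.4: 2.9; 10: 0.7; 20: 2.1; 31: 9.7; 44: 18.8; 59: 36.6; 76: 65.9
- ash run (time / s: [product] / mM): 3.4: 0; 10: 3.3; 20: 3.0; 31: 0.9; 44: 2.7; 59: 8.8; 76: 9.6
- elm run (time / s: [product] / mM): 3.4: 1.5; 10: 1.3; 20: 4.1; 31: 16.7; 44: 50.0; 59: 99.6; 76: 131.7

(scatter of a reading: 2 mM)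

- Overall: substrate + reagent -> product, with catalyst as catalyst.
- Constant volume, constant temperature.
- Readings of a species count what is bound in complexes too.
- "The second partner" is reagent.
- An order is taken over about fifteen percent of the charge, up and down.

1. how the opening rate goes with [reagent] round the charge of the maple run: the exponent of the rate at two percent of substrate gone to product
2. how the opening rate goes with [substrate] round the charge of the maple run: the exponent of the rate at two percent of substrate gone to product (one fixed amount of product, the same in the runs compared)
3. the ash run starts with 50.0 mM less of substrate and of reagent than the maple run, and with no product. Compared where both hold the same amount of substrate, once fifteen percent of what the ash run was charged with has turned into product, is the ash run faster, slower or alike (within a tenth)?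
4. product in the cedar run at 76 s, as a share of the substrate charged

The elm run holds 1.50 times the substrate of the maple run, with equal reagent and catalyst. Yet at 76 s it holds twice the product of the maple run. A first-order decay turns equal shares, but these shares are 87.8% in elm and 65.9% in maple.

**The reckoning.** I suppose that product breeds product (autocatalysis), so that the growth rate of ln c(product) is proportional to c(substrate) left. From 44 s to 76 s, the maple run grows at 0.0392 s⁻¹ with 57.7 mM of substrate left on average. From 31 s to 44 s, the elm run grows at 0.0844 s⁻¹ with 117 mM left. Elm grows faster than maple, and it has more substrate left. Dividing gives 0.680 L mol⁻¹ s⁻¹ for maple and 0.723 L mol⁻¹ s⁻¹ for elm. That clears the puzzle: the larger charge breeds faster. Their mean, 0.702 L mol⁻¹ s⁻¹, is the growth constant g: growth of product per mM of product, per mM of substrate left.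

At fixed charge, g makes the odds c(product)/c(substrate) rise as exp(g·charge·t). The elm run stands at 33.3% of its charge at 44 s. I take cedar to be a quarter through by then, which gives 97.4% at 76 s.

Where ash has made 7.50 mM, maple has made 0.0575 M. Both then hold 0.0425 M of substrate and 0.1925 M of unconverted reagent. The rule therefore puts ash at 0.130 of the maple rate, slower. The maple and elm stretches behind g share 250 mM of reagent, so g gives no reagent order.

**The forecast.** It gives 0.9 (0.4 to 1.4) for reagent, 0.7 (0.3 to 1.1) for substrate, slower for ash, and 87% (77% to 95%) for cedar, lower than my figure. On ash it agrees with me: at equal substrate, ash “holds far less product, so it is slower”.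

**The flask.** It gives 0.46 for reagent, 0.93 for substrate, slower for ash, and 93.3% for cedar.

    catalyst + substrate ⇌ catalyst-substrate complex (0.9900 L mol⁻¹ s⁻¹, 1.040 s⁻¹)
    catalyst-substrate complex + reagent → product + catalyst (3.640 L mol⁻¹ s⁻¹)
    substrate + reagent + product → 2 product (6.780 L² mol⁻² s⁻¹)
    substrate + reagent ⇌ idle substrate-reagent adduct, settled at all times (4.350 L mol⁻¹)

**Two uses.** Cedar's 93.3% lies below my 97.4% and above the forecast's 87%. At equal substrate, the ash run goes at 0.14 of the maple rate, and the product ratio was 0.130. In the ash run, going from a quarter to half of the charge raises the odds by a factor of 3, so g allows 31.3 s. The ash run takes 31.7 s.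

The readings were generated by integration for an exercise, noise included.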